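The route rests on disconnecting the O1–C2 bond of the pyran ring bound to C7 of the benzotropolone. Its 2,3-cis array is stored in a (Z)-olefin: a Wittig reaction joins an A-ring phosphonium salt to a benzotropolone-7-carbaldehyde, made in one biomimetic oxidative coupling of (−)-epicatechin with 2,3,4-trihydroxybenzaldehyde. Catalyst-controlled cis-epoxidation fixes C3; the key step then unveils the ortho phenoxide, which opens the cis-epoxide 6-endo at C2 with inversion, closing the last ring and completing the cis stereodiad. It exploits that C2 is allylic to the C6=C7 bond of the seven-membered ring and vinylogous to the C5 carbonyl, hence SN2-active.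

Key step: step 10

Remark: the benzotropolone is written throughout as the 5-oxo/6-hydroxy tautomer of the target SMILES, and step 1 is assumed to follow the theaflavin pathway (C5 of 2 bonds to C6′ of the epicatechin quinone, C3 of 2 to C5′, C4 of 2 is lost as CO2), which places the formyl group at C7.

Step 1
Reactants: 1 (−)-epicatechin; 2 2,3,4-trihydroxybenzaldehyde
Product: 3 3,4,6-trihydroxy-5-oxo-1-[(2R,3R)-3,5,7-trihydroxychroman-2-yl]-5H-benzo[7]annulene-7-carbaldehyde
Conditions: horseradish peroxidase (cat.), H2O2 (3 equiv, slow addition), 2 (2 equiv), acetone/pH 5 citrate–phosphate buffer, rt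
Reagents that add atoms: none
Why: Biomimetic theaflavin-type benzotropolone formation: the B-ring catechol of 1 is oxidised to its o-quinone, C5 of 2 (ortho and para to hydroxyls) adds in a Michael reaction, re-oxidation and 1,2-addition to the central pyrogallol carbonyl give a bicyclo[3.2.1]octane intermediate, and oxidative decarboxylation should leave the seven-membered ring with the formyl group at C7; the (2R,3R) centres of 1 are not touched.

Step 2
Reactants: 3 benzotropolone aldehyde from step 1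
Product: 4 3,4,6-tris(benzyloxy)-1-[(2R,3R)-5,7-bis(benzyloxy)-3-hydroxychroman-2-yl]-5-oxo-5H-benzo[7]annulene-7-carbaldehyde
Conditions: BnBr (7 equiv), K2CO3 (8 equiv), Bu4NI (cat.), DMF, 0 → 40 °C, Ar
Reagents that add atoms: benzyl bromide, BrCc1ccccc1
Why: Williamson etherification of the five phenolic and tropolone hydroxyls with carbonate, which should leave the much less acidic secondary C3 hydroxyl and the aldehyde untouched.

Step 3
Reactants: 5 3,5-bis(benzyloxy)phenol
Product: 6 1-(allyloxy)-3,5-bis(benzyloxy)benzene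
Conditions: allyl bromide, K2CO3, acetone, reflux
Reagents that add atoms: allyl bromide, C=CCBr
Why: Williamson O-allylation of the single free phenol.

Step 4
Reactants: 6 1-(allyloxy)-3,5-bis(benzyloxy)benzene
Product: 7 2-allyl-3,5-bis(benzyloxy)phenol
Conditions: N,N-diethylaniline, 190 °C, Ar
Reagents that add atoms: none
Why: Aromatic Claisen rearrangement ([3,3]-sigmatropic shift, then tautomerisation); the two ortho positions are equivalent, so one regioisomer is expected.

Step 5
Reactants: 7 2-allyl-3,5-bis(benzyloxy)phenol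
Product: 8 [2-allyl-3,5-bis(benzyloxy)phenoxy](tert-butyl)dimethylsilane
Conditions: TBSCl, imidazole, DMF, rt
Reagents that add atoms: tert-butyldimethylsilyl chloride, CC(C)(C)[Si](C)(C)Cl
Why: Standard silylation masks the phenol that will later become O1, so that it survives the ylide and the epoxidation.

Step 6
Reactants: 8 [2-allyl-3,5-bis(benzyloxy)phenoxy](tert-butyl)dimethylsilane
Product: 10 2-[2,4-bis(benzyloxy)-6-(tert-butyldimethylsilyloxy)phenyl]ethan-1-ol, via arylacetaldehyde 9 (not isolated)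
Conditions: OsO4 (2 mol%), NaIO4 (4 equiv), 2,6-lutidine, dioxane/H2O (3:1), rt; extraction; then NaBH4, MeOH, 0 °C
Reagents that add atoms: osmium tetroxide, O=[Os](=O)(=O)=O; sodium periodate (terminal oxidant and oxygen source), [Na+].[O-]I(=O)(=O)=O
Why: Lemieux–Johnson cleavage of the terminal olefin followed by immediate borohydride reduction of the enolisable arylacetaldehyde should give the 2-arylethanol.

Step 7
Reactants: 10 2-[2,4-bis(benzyloxy)-6-(tert-butyldimethylsilyloxy)phenyl]ethan-1-ol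
Product: 12 {2-[2,4-bis(benzyloxy)-6-(tert-butyldimethylsilyloxy)phenyl]ethyl}triphenylphosphonium bromide, via bromide 11 (not isolated)
Conditions: CBr4, PPh3, CH2Cl2, 0 °C; evaporation; then PPh3, MeCN, 82 °C
Reagents that add atoms: carbon tetrabromide, BrC(Br)(Br)Br; triphenylphosphine, c1ccc(cc1)P(c1ccccc1)c1ccccc1
Why: Appel bromination of the primary alcohol and SN2 quaternisation of triphenylphosphine by the primary bromide, telescoped.

Step 8
Reactants: 4 pentabenzyl benzotropolone-7-carbaldehyde; 12 phosphonium bromide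
Product: 14 3,4,6-tris(benzyloxy)-1-[(2R,3R)-5,7-bis(benzyloxy)-3-hydroxychroman-2-yl]-7-{(1Z)-3-[2,4-bis(benzyloxy)-6-(tert-butyldimethylsilyloxy)phenyl]prop-1-en-1-yl}-5H-benzo[7]annulen-5-one, via ylide 13 (not isolated)
Conditions: 12 (2.5 equiv), KHMDS (2.4 equiv), THF, −78 °C; then 4, −78 → 0 °C
Reagents that add atoms: none
Why: Wittig olefination with a non-stabilised ylide under salt-free conditions, where kinetic formation of the cis-oxaphosphetane should give mainly the (Z)-olefin; one equivalent of ylide is spent on the free C3 hydroxyl of 4.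

Step 9
Reactants: 14 (Z)-olefin
Product: 15 3,4,6-tris(benzyloxy)-1-[(2R,3R)-5,7-bis(benzyloxy)-3-hydroxychroman-2-yl]-7-{(2S,3R)-3-[2,4-bis(benzyloxy)-6-(tert-butyldimethylsilyloxy)benzyl]oxiran-2-yl}-5H-benzo[7]annulen-5-one
Conditions: (S,S)-Jacobsen Mn(III)(salen)Cl (10 mol%), NMO (5 equiv), mCPBA (2 equiv), CH2Cl2, −78 °C
Reagents that add atoms: meta-chloroperoxybenzoic acid, O=C(OO)c1cccc(Cl)c1
Why: Jacobsen–Katsuki epoxidation of a conjugated cis-olefin, in which the (S,S) catalyst is expected, by analogy with cis-β-methylstyrene and indene, to deliver oxygen to the face giving the (2S,3R) cis-epoxide and thus to fix C3 of the future pyran ring under catalyst control.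

Step 10
Reactants: 15 cis-epoxide
Product: 17 3,4,6-tris(benzyloxy)-1,7-bis[(2R,3R)-5,7-bis(benzyloxy)-3-hydroxychroman-2-yl]-5H-benzo[7]annulen-5-one, via epoxy phenoxide 16 (not isolated)
Conditions: TBAF (1.2 equiv, 1 M in THF), THF, 0 °C → rt; then AcOH
Reagents that add atoms: none
Why: Fluoride cleaves the aryl silyl ether and the tetrabutylammonium phenoxide 16 attacks the cis-epoxide intramolecularly at C2, the carbon on C7 of the benzotropolone, in an SN2 opening (closest known type: base-mediated cyclisation of 2-(3-aryloxiranylmethyl)phenols to flavan-3-ols). The pyran ring O1–C2–C3–C4–C4a–C8a closes in the 6-endo-tet mode by formation of the O1–C2 bond. C3 keeps the (R) configuration set by the catalyst in step 9, and C2 is formed by backside attack with inversion, (S) epoxide carbon to (R) ether carbon, so that the C7 substituent and the C3 oxygen end up cis. The step needs 6-endo attack over 5-exo attack at C3, which would give a 2-substituted dihydrobenzofuran; C2 is allylic to the C6=C7 bond and vinylogously activated by the C5 carbonyl, which should lower the SN2 barrier there, whereas C3 is an unactivated secondary carbon. The acetic acid quench protonates the C3 alkoxide before it can add to C6 of the tropolone ether.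

Step 11
Reactants: 17 bis(flavan-3-ol); 18 3,4,5-tris(benzyloxy)benzoic acid
Product: 19 3,4,6-tris(benzyloxy)-1,7-bis{(2R,3R)-5,7-bis(benzyloxy)-3-[3,4,5-tris(benzyloxy)benzoyloxy]chroman-2-yl}-5H-benzo[7]annulen-5-one
Conditions: 18 (3 equiv), DCC (3 equiv), DMAP (1 equiv), CH2Cl2, rt
Reagents that add atoms: none
Why: Steglich esterification of the two secondary C3 hydroxyls, the only free hydroxyls left, installs both galloyl groups at once with retention at C3.

Step 12
Reactants: 19 per-benzylated digallate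
Product: 20 CNP0283148.1, 3,4,6-trihydroxy-1,7-bis[(2R,3R)-5,7-dihydroxy-3-(3,4,5-trihydroxybenzoyloxy)chroman-2-yl]-5H-benzo[7]annulen-5-one
Conditions: H2 (1 atm), 20% Pd(OH)2/C, THF/MeOH (1:1), rt; filtration under Ar
Reagents that add atoms: none
Why: Hydrogenolysis of the thirteen O-benzyl groups, in which the esters, the pyran C2–O1 bonds and the tropolone ring are expected to survive at 1 atm and room temperature if the reaction is stopped once debenzylation is complete.

Compound list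
1 | (−)-epicatechin, (2R,3R)-2-(3,4-dihydroxyphenyl)chromane-3,5,7-triol | O[C@@H]1Cc2c(O)cc(O)cc2O[C@@H]1c1ccc(O)c(O)c1 | starting material
2 | 2,3,4-trihydroxybenzaldehyde | O=Cc1ccc(O)c(O)c1O | starting material
3 | 3,4,6-trihydroxy-5-oxo-1-[(2R,3R)-3,5,7-trihydroxychroman-2-yl]-5H-benzo[7]annulene-7-carbaldehyde | O=CC1=C(O)C(=O)c2c(O)c(O)cc([C@H]3Oc4cc(O)cc(O)c4C[C@H]3O)c2C=C1 | intermediate
4 | 3,4,6-tris(benzyloxy)-1-[(2R,3R)-5,7-bis(benzyloxy)-3-hydroxychroman-2-yl]-5-oxo-5H-benzo[7]annulene-7-carbaldehyde | O=CC1=C(OCc2ccccc2)C(=O)c2c(OCc3ccccc3)c(OCc3ccccc3)cc([C@H]3Oc4cc(OCc5ccccc5)cc(OCc5ccccc5)c4C[C@H]3O)c2C=C1 | intermediate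
5 | 3,5-bis(benzyloxy)phenol | Oc1cc(OCc2ccccc2)cc(OCc2ccccc2)c1 | starting material
6 | 1-(allyloxy)-3,5-bis(benzyloxy)benzene | C=CCOc1cc(OCc2ccccc2)cc(OCc2ccccc2)c1 | intermediate
7 | 2-allyl-3,5-bis(benzyloxy)phenol | C=CCc1c(O)cc(OCc2ccccc2)cc1OCc1ccccc1 | intermediate
8 | [2-allyl-3,5-bis(benzyloxy)phenoxy](tert-butyl)dimethylsilane | C=CCc1c(O[Si](C)(C)C(C)(C)C)cc(OCc2ccccc2)cc1OCc1ccccc1 | intermediate
9 | 2-[2,4-bis(benzyloxy)-6-(tert-butyldimethylsilyloxy)phenyl]acetaldehyde (not isolated) | O=CCc1c(O[Si](C)(C)C(C)(C)C)cc(OCc2ccccc2)cc1OCc1ccccc1 | intermediate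
10 | 2-[2,4-bis(benzyloxy)-6-(tert-butyldimethylsilyloxy)phenyl]ethan-1-ol | OCCc1c(O[Si](C)(C)C(C)(C)C)cc(OCc2ccccc2)cc1OCc1ccccc1 | intermediate
11 | [3,5-bis(benzyloxy)-2-(2-bromoethyl)phenoxy](tert-butyl)dimethylsilane (not isolated) | BrCCc1c(O[Si](C)(C)C(C)(C)C)cc(OCc2ccccc2)cc1OCc1ccccc1 | intermediate
12 | {2-[2,4-bis(benzyloxy)-6-(tert-butyldimethylsilyloxy)phenyl]ethyl}triphenylphosphonium bromide | [Br-].C(Cc1c(O[Si](C)(C)C(C)(C)C)cc(OCc2ccccc2)cc1OCc1ccccc1)[P+](c1ccccc1)(c1ccccc1)c1ccccc1 | intermediate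
13 | phosphonium ylide of 12 (not isolated) | [CH-](Cc1c(O[Si](C)(C)C(C)(C)C)cc(OCc2ccccc2)cc1OCc1ccccc1)[P+](c1ccccc1)(c1ccccc1)c1ccccc1 | intermediate
14 | 3,4,6-tris(benzyloxy)-1-[(2R,3R)-5,7-bis(benzyloxy)-3-hydroxychroman-2-yl]-7-{(1Z)-3-[2,4-bis(benzyloxy)-6-(tert-butyldimethylsilyloxy)phenyl]prop-1-en-1-yl}-5H-benzo[7]annulen-5-one | CC(C)(C)[Si](C)(C)Oc1cc(OCc2ccccc2)cc(OCc2ccccc2)c1C/C=C\C1=C(OCc2ccccc2)C(=O)c2c(OCc3ccccc3)c(OCc3ccccc3)cc([C@H]3Oc4cc(OCc5ccccc5)cc(OCc5ccccc5)c4C[C@H]3O)c2C=C1 | intermediate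
15 | 3,4,6-tris(benzyloxy)-1-[(2R,3R)-5,7-bis(benzyloxy)-3-hydroxychroman-2-yl]-7-{(2S,3R)-3-[2,4-bis(benzyloxy)-6-(tert-butyldimethylsilyloxy)benzyl]oxiran-2-yl}-5H-benzo[7]annulen-5-one | CC(C)(C)[Si](C)(C)Oc1cc(OCc2ccccc2)cc(OCc2ccccc2)c1C[C@H]6O[C@H]6C1=C(OCc2ccccc2)C(=O)c2c(OCc3ccccc3)c(OCc3ccccc3)cc([C@H]3Oc4cc(OCc5ccccc5)cc(OCc5ccccc5)c4C[C@H]3O)c2C=C1 | intermediate
16 | tetrabutylammonium phenoxide of desilylated 15, with the (2S,3R) epoxide intact (not isolated) | [O-]c1cc(OCc2ccccc2)cc(OCc2ccccc2)c1C[C@H]6O[C@H]6C1=C(OCc2ccccc2)C(=O)c2c(OCc3ccccc3)c(OCc3ccccc3)cc([C@H]3Oc4cc(OCc5ccccc5)cc(OCc5ccccc5)c4C[C@H]3O)c2C=C1.CCCC[N+](CCCC)(CCCC)CCCC | intermediate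
17 | 3,4,6-tris(benzyloxy)-1,7-bis[(2R,3R)-5,7-bis(benzyloxy)-3-hydroxychroman-2-yl]-5H-benzo[7]annulen-5-one | O[C@@H]1Cc2c(OCc3ccccc3)cc(OCc3ccccc3)cc2O[C@@H]1C1=C(OCc2ccccc2)C(=O)c2c(OCc3ccccc3)c(OCc3ccccc3)cc([C@H]3Oc4cc(OCc5ccccc5)cc(OCc5ccccc5)c4C[C@H]3O)c2C=C1 | intermediate
18 | 3,4,5-tris(benzyloxy)benzoic acid | OC(=O)c1cc(OCc2ccccc2)c(OCc2ccccc2)c(OCc2ccccc2)c1 | starting material
19 | 3,4,6-tris(benzyloxy)-1,7-bis{(2R,3R)-5,7-bis(benzyloxy)-3-[3,4,5-tris(benzyloxy)benzoyloxy]chroman-2-yl}-5H-benzo[7]annulen-5-one | O=C(O[C@@H]1Cc2c(OCc3ccccc3)cc(OCc3ccccc3)cc2O[C@@H]1C1=C(OCc2ccccc2)C(=O)c2c(OCc3ccccc3)c(OCc3ccccc3)cc([C@H]3Oc4cc(OCc5ccccc5)cc(OCc5ccccc5)c4C[C@H]3OC(=O)c3cc(OCc4ccccc4)c(OCc4ccccc4)c(OCc4ccccc4)c3)c2C=C1)c1cc(OCc2ccccc2)c(OCc2ccccc2)c(OCc2ccccc2)c1 | intermediate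
20 | CNP0283148.1, 3,4,6-trihydroxy-1,7-bis[(2R,3R)-5,7-dihydroxy-3-(3,4,5-trihydroxybenzoyloxy)chroman-2-yl]-5H-benzo[7]annulen-5-one | O=C(O[C@@H]1Cc2c(O)cc(O)cc2O[C@@H]1c1ccc2c([C@H]3Oc4cc(O)cc(O)c4C[C@H]3OC(=O)c3cc(O)c(O)c(O)c3)cc(O)c(O)c2c(=O)c1O)c1cc(O)c(O)c(O)c1 | target

Total step count: 12. Longest linear sequence: 10 steps (from 5 through steps 3–12).

Steps most likely to fail

Step 1. The oxidative cross-coupling may lose chemoselectivity: either partner can self-couple or over-oxidise, the phloroglucinol ring of 1 can condense with the aldehyde, and peroxide can attack the formyl group. The fallback separates oxidation from C–C bond formation. Setting out from 1, the catechol alone is oxidised with o-chloranil (THF/MeCN, −40 °C) to epicatechin o-quinone F1, used in excess so that it also serves as oxidant for the later stages. Aldehyde 2 is then added as the nucleophile and the mixture is warmed in aqueous buffer under air. Michael addition, bicyclo[3.2.1]octane formation and decarboxylation should then return the route at 3.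

Step 9. Oxygen transfer from the Mn-oxo species is stepwise, so facial selectivity may be insufficient and part of the material may leak to the trans-epoxide; the doubly activated CH2 group and the electron-rich rings may also be oxidised. The fallback gives up catalyst control. Setting out from 14, dimethyldioxirane (acetone, −20 °C) transfers oxygen in a concerted, stereospecific way to both faces. Epoxide 15 and its (2R,3S)-epoxide diastereomer F2 are diastereomers because of the epicatechin-derived centres, and are separated by preparative HPLC. The route is rejoined at 15.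

Step 10. The ring closure may take the wrong course: 5-exo attack of the phenoxide at C3, or addition of the transient alkoxide to C6 of the tropolone ether. The fallback forms the O1–C2 bond by dehydrative etherification instead of epoxide opening. Setting out from 14, osmium-catalysed syn-dihydroxylation with a cinchona ligand of the class used for cis-olefins (enantiomer chosen for the (1S,2R) diol, minor diastereomer removed by chromatography) gives erythro-diol F3. TBAF then frees the phenol to give triol F4. Mitsunobu cyclisation (PPh3, DIAD, THF, 0 °C) displaces the activated hydroxyl on the carbon bound to C7 with inversion, and the route is rejoined at 17.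

Further compounds
F1 | step 1 | epicatechin o-quinone, 4-[(2R,3R)-3,5,7-trihydroxychroman-2-yl]cyclohexa-3,5-diene-1,2-dione | O[C@@H]1Cc2c(O)cc(O)cc2O[C@@H]1C1=CC(=O)C(=O)C=C1
F2 | step 9 | (2R,3S)-epoxide diastereomer of 15 | CC(C)(C)[Si](C)(C)Oc1cc(OCc2ccccc2)cc(OCc2ccccc2)c1C[C@@H]6O[C@@H]6C1=C(OCc2ccccc2)C(=O)c2c(OCc3ccccc3)c(OCc3ccccc3)cc([C@H]3Oc4cc(OCc5ccccc5)cc(OCc5ccccc5)c4C[C@H]3O)c2C=C1
F3 | step 10 | 3,4,6-tris(benzyloxy)-1-[(2R,3R)-5,7-bis(benzyloxy)-3-hydroxychroman-2-yl]-7-{(1S,2R)-3-[2,4-bis(benzyloxy)-6-(tert-butyldimethylsilyloxy)phenyl]-1,2-dihydroxypropyl}-5H-benzo[7]annulen-5-one | CC(C)(C)[Si](C)(C)Oc1cc(OCc2ccccc2)cc(OCc2ccccc2)c1C[C@@H](O)[C@@H](O)C1=C(OCc2ccccc2)C(=O)c2c(OCc3ccccc3)c(OCc3ccccc3)cc([C@H]3Oc4cc(OCc5ccccc5)cc(OCc5ccccc5)c4C[C@H]3O)c2C=C1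
F4 | step 10 | 3,4,6-tris(benzyloxy)-1-[(2R,3R)-5,7-bis(benzyloxy)-3-hydroxychroman-2-yl]-7-{(1S,2R)-3-[2,4-bis(benzyloxy)-6-hydroxyphenyl]-1,2-dihydroxypropyl}-5H-benzo[7]annulen-5-one | Oc1cc(OCc2ccccc2)cc(OCc2ccccc2)c1C[C@@H](O)[C@@H](O)C1=C(OCc2ccccc2)C(=O)c2c(OCc3ccccc3)c(OCc3ccccc3)cc([C@H]3Oc4cc(OCc5ccccc5)cc(OCc5ccccc5)c4C[C@H]3O)c2C=C1
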